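## Retrosynthetic overview

- **Feature:** in the dihydropyran ring (O1–C2–C3–C4–C5=C6), O1–C2 is the β-alkoxy bond of the aldehyde on C3. C2 and C3 can therefore exchange by retro-oxa-Michael opening and enolisation. C4 cannot, so only C4 needs asymmetric synthesis.
- Target ⇒ its catechol acetonide ⇒ open enol dialdehyde, by cutting O1–C2 (oxa-Michael). This is the only lasting ring that is built, and it closes last.
- Open enol dialdehyde ⇒ enol lactone carrying the ethylidene enal + hydroxytyrosol acetonide. One acyl transfer sets the ester and frees the formylacetate enol. This opens the temporary pyranone ring made two steps after the Michael addition.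
- Enol lactone ⇒ Michael adduct (Fukuyama reduction, lactol oxidation, acetal hydrolysis) ⇒ dienal + thiomalonate. Iminium catalysis forms C4–C5 and sets C4.
- Dienal ⇒ crotonaldehyde + acrolein (α-iodination, acetal, Heck), so the ethylidene is carried in from the start.

Key step: step 10

**Remarks on the chemistry**
- An enal that already bears CH2CO2R on its γ-carbon is a vinylogous 1,3-dicarbonyl compound and would end as a push–pull dienamine on the amine catalyst. The acetate carbon is therefore the enal carbonyl of the Michael acceptor itself, raised to the acid level later.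
- A late cross-aldol condensation with acetaldehyde would have to run beside an acidic malonate or formylacetate C–H and beside acetaldehyde self-condensation. The ethylidene enal is therefore brought in masked, from crotonaldehyde.
- The malonate carbon of the Michael adduct, the hemiacetal carbon of the lactol and the enol geometry carry no information for the target and are left undefined. The descriptor at the C4 carbon changes from S to R along the route by CIP priority only.

## Route

Step 1
Reactants: 1 hydroxytyrosol
Product: 2 hydroxytyrosol acetonide 2-(2,2-dimethyl-1,3-benzodioxol-5-yl)ethanol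
Conditions: Me2C(OMe)2, TsOH·H2O (cat.), toluene, reflux, 4 Å MS as MeOH trap; short aqueous acid wash
Reagents that add atoms: 2,2-dimethoxypropane, COC(C)(C)OC
Why: Acid-catalysed transketalisation closes the five-membered benzodioxole on the catechol, and any mixed ketal on the primary alcohol falls off in the aqueous wash.

Step 2
Reactants: 3 (E)-crotonaldehyde
Product: 4 (Z)-2-iodobut-2-enal
Conditions: I2, K2CO3, DMAP (20 mol %), THF/H2O, rt
Reagents that add atoms: iodine, II
Why: Baylis–Hillman-type α-iodination (DMAP adds to C3, the enolate is iodinated at C2, DMAP leaves by E1cB) gives the more stable Z isomer with formyl trans to methyl, the geometry needed later.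

Step 3
Reactants: 4 (Z)-2-iodobut-2-enal
Product: 5 (Z)-2-iodo-1,1-dimethoxybut-2-ene
Conditions: HC(OMe)3, CSA (cat.), MeOH, rt
Reagents that add atoms: trimethyl orthoformate, COC(OC)OC
Why: Orthoformate acetalisation masks the branched aldehyde, so that in step 5 only the new unbranched enal can form an iminium ion and the methyl-bearing alkene terminus has no carbonyl activation of its own.

Step 4
Reactants: 5 (Z)-2-iodo-1,1-dimethoxybut-2-ene; 6 acrolein
Product: 7 (2E,4E)-4-(dimethoxymethyl)hexa-2,4-dienal
Conditions: Pd(OAc)2 (5 mol %), n-Bu4NCl, NaHCO3, DMF, BHT, rt to 40 °C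
Reagents that add atoms: none
Why: Heck vinylation under phase-transfer (ammonium chloride) conditions keeps the geometry of the vinyl iodide (chain cis to methyl), gives the new C2=C3 bond E by syn insertion and syn β-hydride elimination, and runs cool enough for acrolein and the acetal.

Step 5
Reactants: 7 (2E,4E)-4-(dimethoxymethyl)hexa-2,4-dienal; 8 methyl 3-(ethylsulfanyl)-3-oxopropanoate
Product: 9 methyl (3S,4E)-4-(dimethoxymethyl)-2-[(ethylsulfanyl)carbonyl]-3-(2-oxoethyl)hex-4-enoate (both C2 epimers)
Conditions: (R)-2-[diphenyl(trimethylsilyloxy)methyl]pyrrolidine (10 mol %), PhCO2H (10 mol %), toluene, 0 °C to rt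
Reagents that add atoms: none
Why: Iminium-catalysed Michael addition with a diarylprolinol silyl ether, in which the CPh2OTMS group of the (R)-catalyst covers the Si face of C3 in the s-trans E-iminium ion so that 8 adds to the Re face and sets the future C4 (S here, R once the neighbouring carbon is sp2), and attack at C3 rather than at the methyl-bearing C5 follows the known 1,4-preference of linear 2,4-dienals with soft carbon acids under this catalysis.

Step 6
Reactants: 9 Michael adduct
Product: 11 lactol methyl (4R)-4-[(2E)-1,1-dimethoxybut-2-en-2-yl]-2-hydroxy-3,4-dihydro-2H-pyran-5-carboxylate, via open enol aldehyde 10 (not isolated)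
Conditions: Et3SiH, Pd/C (10 wt % Pd), acetone, rt
Reagents that add atoms: none
Why: In the Fukuyama reduction zerovalent palladium inserts only into the C–S bond of the thioester and the silane delivers hydride, leaving ester, aldehyde, acetal and the trisubstituted alkene alone, and the freed formylacetate enol adds to the δ-aldehyde and rests as the six-membered lactol.

Step 7
Reactants: 11 lactol
Product: 12 methyl (4R)-4-[(2E)-1,1-dimethoxybut-2-en-2-yl]-2-oxo-3,4-dihydro-2H-pyran-5-carboxylate
Conditions: n-Pr4N[RuO4] (5 mol %), NMO, 4 Å MS, CH2Cl2, rt
Reagents that add atoms: none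
Why: Ley–Griffith oxidation of the lactol to the lactone under neutral anhydrous conditions raises the future acetate carbon to the acid level and masks the acidic enol as an enol ester, so no C–H acid is left when the enal is unveiled.

Step 8
Reactants: 12 enol lactone acetal
Product: 13 methyl (4R)-2-oxo-4-[(2E)-1-oxobut-2-en-2-yl]-3,4-dihydro-2H-pyran-5-carboxylate
Conditions: SiO2 wetted with 10 % aq. oxalic acid, CH2Cl2, rt
Reagents that add atoms: water, O
Why: The acetal of an α,β-unsaturated aldehyde ionises through an allyl-stabilised oxocarbenium ion and is hydrolysed on wet acidic silica much faster than the enol lactone or the ester reacts, and the E geometry is the stable one.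

Step 9
Reactants: 13 enal enol lactone; 2 hydroxytyrosol acetonide
Product: 14 open enol dialdehyde methyl (3R,4E)-3-{2-[2-(2,2-dimethyl-1,3-benzodioxol-5-yl)ethoxy]-2-oxoethyl}-4-formyl-2-(hydroxymethylidene)hex-4-enoate
Conditions: DMAP (5 mol %), CH2Cl2, −20 to 0 °C; cold aq. citric acid wash; crude, no chromatography
Reagents that add atoms: none
Why: The enol lactone is a vinylogous anhydride whose leaving group is the stabilised formylacetate enolate, so nucleophilic-catalysis acyl transfer passes the acyl group to the primary alcohol, which installs the hydroxytyrosyl ester and frees the enol in one event without touching C4.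

Step 10
Reactants: 14 open enol dialdehyde
Product: 15 methyl (2S,3R,4R)-4-{2-[2-(2,2-dimethyl-1,3-benzodioxol-5-yl)ethoxy]-2-oxoethyl}-3-formyl-2-methyl-3,4-dihydro-2H-pyran-5-carboxylate
Conditions: Et3N (0.2 equiv), AcOH (0.1 equiv), toluene (0.02 M), rt to 40 °C, until the isomer distribution no longer changes; buffered silica
Reagents that add atoms: none
Why: Et3N deprotonates the formylacetate enol of 14 (a vinylogous carboxylic acid), its oxygen adds to C2, the β-carbon of the ethylidene enal, and the aldehyde enolate so formed is protonated at C3, which is the intramolecular oxa-Michael addition by which secoiridoid aglycone dialdehydes close. The ring O1–C2–C3–C4–C5=C6 closes 6-endo-trig, and O-attack at C2 is the only productive mode, because C-attack by C5 would give a cyclobutane and 1,2-addition to the formyl group gives only a hemiacetal that reopens. As 15 is a β-alkoxy aldehyde whose leaving group is a stabilised enolate, E1cB opening back to 14 and enolisation at C3 stay fast under the same base, so C2 (face of the enal attacked) and C3 (face of protonation) are placed by equilibrium and not by the first closure or the alkene geometry. The controlling element is C4, which has no acidic hydrogen and no leaving group in reach of a carbanion: with its acetate arm pseudoequatorial on the half-chair, only the 2,3-trans/3,4-trans isomer can hold formyl and methyl equatorial as well. The step thus needs the (2S,3R) pair out of four C2/C3 combinations, and its closest competitor is the C2 epimer, which escapes the allylic A(1,2) strain between the arm and the C5 ester by turning arm and formyl axial. Isomers separated from 15 are put back under the same conditions, since all of them return to 14.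

Step 11
Reactants: 15 catechol acetonide of the target
Product: 16 target methyl (2S,3R,4R)-4-{2-[2-(3,4-dihydroxyphenyl)ethoxy]-2-oxoethyl}-3-formyl-2-methyl-3,4-dihydro-2H-pyran-5-carboxylate
Conditions: TFA/H2O (9:1), CH2Cl2, 0 °C to rt, N2
Reagents that add atoms: none
Why: Acid hydrolysis of the 2,2-dimethyl-1,3-benzodioxole through an aryloxy-stabilised oxocarbenium ion frees the catechol, while the vinylogous carbonate, both esters and the aldehyde tolerate cold aqueous TFA and C4 has no pathway for exchange.

## Compound list

1 | hydroxytyrosol | OCCc1ccc(O)c(O)c1 | starting material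
2 | hydroxytyrosol acetonide | OCCc1ccc2OC(C)(C)Oc2c1 | intermediate
3 | (E)-crotonaldehyde | C/C=C/C=O | starting material
4 | (Z)-2-iodobut-2-enal | C/C=C(\I)C=O | intermediate
5 | (Z)-2-iodo-1,1-dimethoxybut-2-ene | C/C=C(\I)C(OC)OC | intermediate
6 | acrolein | C=CC=O | starting material
7 | (2E,4E)-4-(dimethoxymethyl)hexa-2,4-dienal | C/C=C(\C=C\C=O)C(OC)OC | intermediate
8 | methyl 3-(ethylsulfanyl)-3-oxopropanoate | CCSC(=O)CC(=O)OC | starting material
9 | Michael adduct, methyl (3S,4E)-4-(dimethoxymethyl)-2-[(ethylsulfanyl)carbonyl]-3-(2-oxoethyl)hex-4-enoate | O=CC[C@H](/C(=C\C)C(OC)OC)C(C(=O)OC)C(=O)SCC | intermediate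
10 | open enol aldehyde, methyl (3R,4E)-4-(dimethoxymethyl)-2-(hydroxymethylidene)-3-(2-oxoethyl)hex-4-enoate (not isolated) | O=CC[C@H](/C(=C\C)C(OC)OC)C(=CO)C(=O)OC | intermediate
11 | lactol, methyl (4R)-4-[(2E)-1,1-dimethoxybut-2-en-2-yl]-2-hydroxy-3,4-dihydro-2H-pyran-5-carboxylate | COC(=O)C1=COC(O)C[C@@H]1/C(=C\C)C(OC)OC | intermediate
12 | enol lactone acetal, methyl (4R)-4-[(2E)-1,1-dimethoxybut-2-en-2-yl]-2-oxo-3,4-dihydro-2H-pyran-5-carboxylate | COC(=O)C1=COC(=O)C[C@@H]1/C(=C\C)C(OC)OC | intermediate
13 | enal enol lactone, methyl (4R)-2-oxo-4-[(2E)-1-oxobut-2-en-2-yl]-3,4-dihydro-2H-pyran-5-carboxylate | COC(=O)C1=COC(=O)C[C@@H]1/C(C=O)=C\C | intermediate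
14 | open enol dialdehyde (precursor of the key step) | COC(=O)C(=CO)[C@H](CC(=O)OCCc1ccc2OC(C)(C)Oc2c1)/C(C=O)=C\C | intermediate
15 | catechol acetonide of the target, (2S,3R,4R) | COC(=O)C1=CO[C@@H](C)[C@H](C=O)[C@H]1CC(=O)OCCc1ccc2OC(C)(C)Oc2c1 | intermediate
16 | CNP0172886.1, (2S,3R,4R) | COC(=O)C1=CO[C@@H](C)[C@H](C=O)[C@H]1CC(=O)OCCc1ccc(O)c(O)c1 | target

## Step count

- Total step count: 11.
- Longest linear sequence: 10 (steps 2 to 11, from crotonaldehyde).

## Steps most likely to fail

**Step 10.**
- *Risk:* the equilibrium may rest not on 15 but on its C2 epimer, in which arm and formyl turn axial and the methyl stays equatorial, or on a mixture. The isomers may also keep exchanging on silica, so that sorting them as aldehydes fails.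
- *Fallback:* stereocontrol by sorting frozen derivatives with recycling, instead of by the position of the equilibrium.
  - It sets out from 15, taken as the crude isomer mixture of step 10, and comes back at 16.
  - HC(OMe)3, PPTS and MeOH turn the aldehydes into dimethyl acetals. These have neither an acidic C3–H nor an acceptor for ring opening, so they can be chromatographed.
  - The all-trans dimethyl acetal F1 is collected. Aqueous TFA removes its acetal and acetonide together to give 16.
  - The other acetals are hydrolysed on wet acidic silica and go back into step 10.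

**Step 5.**
- *Risk:* addition may run 1,6 at the methyl-bearing terminus. Deprotonation of that methyl group may tie the catalyst up as a trienamine. Slow addition next to the branched substituent may let uncatalysed addition erode the facial selectivity.
- *Fallback:* ethylidene built after C4 instead of before it.
  - It sets out from 3 and 8 and comes back at 13.
  - Cross-metathesis of 3 with 4,4-diethoxybut-1-ene (Hoveyda–Grubbs second-generation catalyst, CH2Cl2, reflux) gives (E)-5,5-diethoxypent-2-enal F2, which has no second alkene and no acidified γ-hydrogen.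
  - Addition of 8 under the catalyst of step 5 gives the Michael adduct F3.
  - Et3SiH with Pd/C gives the lactol F4, and n-Pr4N[RuO4]/NMO gives the enol lactone acetal F5.
  - TMSOTf/i-Pr2NEt then turns the acetal into the ethyl enol ether F6.
  - BF3·OEt2 adds F6 to acetaldehyde diethyl acetal (enol ether–acetal condensation of the Mukaiyama type) to give the β-ethoxy acetal F7.
  - Aqueous acid hydrolyses the acetal and eliminates ethanol to give 13.

**Step 4.**
- *Risk:* acrolein and the dienal may polymerise under the coupling conditions, and slow coupling of the hindered iodide may allow loss of alkene geometry.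
- *Fallback:* robust acrylate coupling followed by redox adjustment.
  - It sets out from 5 and comes back at 7.
  - The Heck reaction is run with methyl acrylate to give the dienoate methyl (2E,4E)-4-(dimethoxymethyl)hexa-2,4-dienoate F8.
  - i-Bu2AlH (CH2Cl2, −78 °C) reduces it to the dienol (2E,4E)-4-(dimethoxymethyl)hexa-2,4-dien-1-ol F9.
  - MnO2 oxidises the allylic alcohol to 7.

## Further compounds

F1 | step 10 | all-trans dimethyl acetal of 15 | COC(=O)C1=CO[C@@H](C)[C@H](C(OC)OC)[C@H]1CC(=O)OCCc1ccc2OC(C)(C)Oc2c1
F2 | step 5 | (E)-5,5-diethoxypent-2-enal | CCOC(C/C=C/C=O)OCC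
F3 | step 5 | Michael adduct, methyl 5,5-diethoxy-2-[(ethylsulfanyl)carbonyl]-3-(2-oxoethyl)pentanoate, C3 configured as C4 of the target | O=CC[C@H](CC(OCC)OCC)C(C(=O)OC)C(=O)SCC
F4 | step 5 | lactol, methyl 4-(2,2-diethoxyethyl)-2-hydroxy-3,4-dihydro-2H-pyran-5-carboxylate, C4 as in 11 | COC(=O)C1=COC(O)C[C@@H]1CC(OCC)OCC
F5 | step 5 | enol lactone acetal, methyl 4-(2,2-diethoxyethyl)-2-oxo-3,4-dihydro-2H-pyran-5-carboxylate, C4 as in 12 | COC(=O)C1=COC(=O)C[C@@H]1CC(OCC)OCC
F6 | step 5 | ethyl enol ether, methyl 4-(2-ethoxyethenyl)-2-oxo-3,4-dihydro-2H-pyran-5-carboxylate, E/Z mixture | COC(=O)C1=COC(=O)C[C@@H]1C=COCC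
F7 | step 5 | β-ethoxy acetal, methyl 2-oxo-4-(1,1,3-triethoxybutan-2-yl)-3,4-dihydro-2H-pyran-5-carboxylate, side-chain isomers | COC(=O)C1=COC(=O)C[C@@H]1C(C(C)OCC)C(OCC)OCC
F8 | step 4 | methyl (2E,4E)-4-(dimethoxymethyl)hexa-2,4-dienoate | C/C=C(\C=C\C(=O)OC)C(OC)OC
F9 | step 4 | (2E,4E)-4-(dimethoxymethyl)hexa-2,4-dien-1-ol | C/C=C(\C=C\CO)C(OC)OC
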